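The spring run at 15.0 h and the autumn run at 1.00 h hold nearly the same mixture, E 8.1% against 8.6% and D 40.6% against 40.0%, though autumn arrives sooner. Time is therefore a poor clock for D. Spring's last reading gives 2.51 for the exposure a, the natural logarithm of one over the fraction of E left. Taking E + Z → Q as pseudo-first-order in E at each moment, a sums the Z that E has met.

all flasks: E 17 mM
- spring: Z 2 equiv; run made earlier
- autumn: Z 4.5 equiv; run made earlier
- flask: Z 3.00 equiv; time 12 h
- spring (time / h: D / %, Q / %, E / %): 1.33: 27.6, 32.7, 22.7; 4.00: 38.8, 22.8, 12.1; 6.00: 39.7, 20.0, 10.2; 10.0: 39.0, 17.4, 8.2; 15.0: 40.6, 17.9, 8.1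
- autumn (time / h: D / %, Q / %, E / %): 1.00: 40.0, 18.3, 8.6; 2.00: 31.5, 7.1, 2.8; 4.00: 14.7, 0.8, 0.5; 8.00: 3.2, 0, 0.4; 15.0: 0.8, 0, 0

(scatter of a reading: 0.5 percentage points)
- a species is counted by the E in it: one L counts as two
- amounts and yields of Q count L too
- candidate steps: E + Z -> Q; 2 Z -> G; Z + D -> X; E + Q <-> L; E <-> J; Z + Q -> D
- in an amount of Q, one L counts as one Q
- equivalents of Z to E, everything else as given, that leave most D at 12 h
- the amount of D then, in percent of the E charged
- the amount of D with the amounts as given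

Along a in the spring run, D rises from zero to 27.6% at a = 1.48, an average of about 18.6% of the E charged per unit of a. It bends flat between a = 2.28 (39.7%) and 2.51. In autumn it then falls to 31.5% at a = 3.58 and to 14.7% at a = 5.30, a loose figure since that E equals the scatter. It runs down to 0.8%.

Counting Q + 2D + 3X, with X the remainder, spring has taken up 1.99 of its 2 equiv, so it stops at the knee, and 2 equiv is this reckoning's best charge. Autumn's tally is 2.46 at 2.00 h and 2.82 at 4.00 h. With some Z lost to G, the flask's 3.00 equiv should end between them, and D between those two readings.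

The forecast gives 2 equiv, 40.5% and 21% for the flask, holding that “D then peaks near 41% at a ≈ 2.4, which is almost exactly where 2 equiv stops”.

    E + Z → Q (k = 0.0142 M⁻¹ s⁻¹)
    2 Z → G (k = 2.96 × 10⁻⁴ M⁻¹ s⁻¹)
    Z + D → X (k = 0.00700 M⁻¹ s⁻¹)
    E + Q ⇌ L, settled at all times (K = 67.0 M⁻¹)
    E ⇌ J (K = 1.89, k = 2.05 × 10⁻⁶ s⁻¹)
    Z + Q → D (k = 0.0176 M⁻¹ s⁻¹)

The simulation gives 23.9% for the flask at 12 h, and 39.8% at the best charge of 2.04 equiv. Moving Z to 2.82 equiv or 3.17 equiv shifts the flask's D by 5 points. With 1.03% of E left, the flask stands at a = 4.58, past the knee at 2.51, on the falling arm. The neighbour charged with 0.750 equiv keeps 33.4% of E, so a = 1.10, short of the knee, and it holds 15.1% of D.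

The runs were generated by integration with made-up constants.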